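Ring A (C1–C5, C10) is read as the cyclohexene of an intramolecular Diels–Alder reaction. A 2-silyloxydiene (C10=C1–C2=C3) on C9 of a fully substituted cyclopentane (ring C) adds across the distal C4=C5 bond of an allenyl ketone on C8. One operation forms C3–C4 and C5–C10, closes rings A and B, builds the gem-dimethyl carbon C4 and the methyl-bearing C10, and leaves a C5=C6–C7=O enone and a C1 enol ether that later deliver the 5-OH, 7-OAc and 1-OAc groups. Ring C comes from an organocatalytic double Michael cascade; the spiro epoxy-lactone is closed last.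

Key step: step 13

Remark: atoms are numbered as in the cassane skeleton (ring A C1–C5/C10, ring B C5–C10, ring C C8, C9, C11, C12, C14; C12 is the spiro carbon; α/β as in steroid drawings); the catalyst enantiomer in step 4 is assigned from the usual shielding model of the iminium ion.

Step 1
Reactants: 1 (E)-2-methylbut-2-enoyl chloride (tigloyl chloride)
Product: 2 S-ethyl (E)-2-methylbut-2-enethioate
Conditions: EtSH, Et3N, CH2Cl2, 0 °C
Reagents that add atoms: ethanethiol CCS
Why: Thioesterification of the acid chloride by the thiol under base (acyl substitution) should be fast and leaves the (E)-alkene untouched.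

Step 2
Reactants: 2 S-ethyl (E)-2-methylbut-2-enethioate
Product: 3 S-ethyl (E)-4-bromo-2-methylbut-2-enethioate
Conditions: NBS, AIBN (cat.), PhCF3, 80 °C
Reagents that add atoms: N-bromosuccinimide O=C1CCC(=O)N1Br
Why: Wohl–Ziegler radical bromination should occur mainly at the γ-methyl group, as with tiglate esters, and the conjugated (E)-alkene is retained.

Step 3
Reactants: 3 S-ethyl (E)-4-bromo-2-methylbut-2-enethioate; 4 Meldrum's acid (2,2-dimethyl-1,3-dioxane-4,6-dione)
Product: 5 5-[(E)-4-(ethylsulfanyl)-3-methyl-4-oxobut-2-en-1-yl]-2,2-dimethyl-1,3-dioxane-4,6-dione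
Conditions: 4 (excess), K2CO3, DMF, 0 °C to rt
Reagents that add atoms: none
Why: SN2 C-alkylation of the Meldrum's acid anion by the primary allylic bromide should give the mono-alkylated carbon acid, the excess of 4 holding back a second alkylation.

Step 4
Reactants: 5 mono-alkylated Meldrum's acid; 6 methyl (E)-4-oxobut-2-enoate
Product: 7 ring-C aldehyde (all-trans cyclopentane spiro-fused at C12 to the dioxanedione; 14β-CO2Me, 8α-CHO, 9β-CH(CH3)C(O)SEt, C10 epimers)
Conditions: (R)-α,α-diphenylprolinol trimethylsilyl ether (cat.), NaOAc (cat.), CH2Cl2, 0 °C to rt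
Reagents that add atoms: none
Why: Iminium–enamine double Michael cascade: C12 of the carbon acid adds to C14 of the enal iminium ion on the face left open by the diarylmethyl group, which sets C14, and the enamine then closes ring C by 5-exo Michael addition of C8 to C9 of the thioenoate, giving the 14β,8α,9β trans,trans array that is also the thermodynamic one at the epimerisable C8.

Step 5
Reactants: 7 ring-C aldehyde
Product: 8 acylal acid (C7 methoxy acetal carbon linked through oxygen to the 12α-carbonyl in a six-membered pseudo-ester ring; 12β-CO2H)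
Conditions: MeOH, CH2Cl2, 40 °C
Reagents that add atoms: methanol CO
Why: Hemiacetal formation at the C7 aldehyde followed by intramolecular acyl transfer (alcoholysis of the Meldrum's acid ring with loss of acetone) can reach, through a six-membered transition state, only the ring carbonyl cis to the C8 substituent, so the α carboxyl becomes the bridged pseudo-ester and the β carboxyl the free acid, which sets C12.

Step 6
Reactants: 8 acylal acid
Product: 10 12β-formyl acylal, via acid chloride 9 (not isolated)
Conditions: 1-chloro-N,N,2-trimethylprop-1-en-1-amine, CH2Cl2, 0 °C; then LiAlH(OtBu)3, THF, −78 °C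
Reagents that add atoms: none
Why: Neutral conversion of the hindered acid into its chloride and partial reduction of an acid chloride by the bulky hydride LiAlH(OtBu)3 should stop at the aldehyde and spare thioester, methyl ester and pseudo-ester, with C12 untouched.

Step 7
Reactants: 10 12β-formyl acylal
Product: 11 12β-(2-methoxyethenyl) acylal (E/Z mixture)
Conditions: MeOCH2PPh3Cl, KN(SiMe3)2, THF, −78 to 0 °C
Reagents that add atoms: (methoxymethyl)triphenylphosphonium chloride COC[P+](c1ccccc1)(c1ccccc1)c1ccccc1.[Cl-]
Why: Wittig methoxymethylenation of the non-enolisable neopentyl aldehyde adds the carbon that becomes the lactone acetal carbon, the aldehyde reacting far faster with the ylide than the thioester.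

Step 8
Reactants: 11 12β-(2-methoxyethenyl) acylal
Product: 12 vinyl ketone (9β-CH(CH3)C(O)CH=CH2)
Conditions: tributyl(vinyl)stannane, Pd2(dba)3 (cat.), tri(2-furyl)phosphine, CuOP(O)Ph2, THF, 50 °C
Reagents that add atoms: tributyl(vinyl)stannane C=C[Sn](CCCC)(CCCC)CCCC
Why: Liebeskind–Srogl-type ketone synthesis (Pd-catalysed, copper phosphinate-mediated coupling of a thioester with an organostannane) should turn only the thioester into the vinyl ketone under neutral conditions.

Step 9
Reactants: 12 vinyl ketone
Product: 13 silyl dienol ether (9β-[(Z)-C(CH3)=C(OTIPS)–CH=CH2])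
Conditions: TIPSOTf, Et3N, CH2Cl2, −78 to 0 °C
Reagents that add atoms: triisopropylsilyl trifluoromethanesulfonate CC(C)[Si](OS(=O)(=O)C(F)(F)F)(C(C)C)C(C)C
Why: Soft enolisation and O-silylation can only occur at C10, the single α-hydrogen of the vinyl ketone, and should give the cross-conjugated dienol ether with the larger C9 substituent cis to the silyloxy group (Z), the geometry needed in step 13.

Step 10
Reactants: 13 silyl dienol ether
Product: 14 aldehyde benzyl ester (8α-CHO, 12α-CO2Bn)
Conditions: BnOH, K2CO3 (cat.), THF, 0 °C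
Reagents that add atoms: benzyl alcohol OCc1ccccc1
Why: Base-catalysed transesterification of the activated pseudo-ester by benzyl alcohol releases the hemiacetal, which collapses to the C7 aldehyde, far faster than the methyl ester or the hindered silyl enol ether can react.

Step 11
Reactants: 14 aldehyde benzyl ester
Product: 15 allenyl carbinol (8α-CH(OH)–CH=C=C(CH3)2, C7 epimers)
Conditions: 3-methylbuta-1,2-diene, n-BuLi, THF, −78 °C; then 14; AcOH, −78 °C
Reagents that add atoms: 3-methylbuta-1,2-diene CC(C)=C=C
Why: 1,2-Addition of lithiated 1,1-dimethylallene, which reacts through its allenic carbon because the propargylic terminus is tertiary, to the aldehyde at −78 °C gives the α-allenyl alcohol while the esters are spared, and the C7 configuration is irrelevant.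

Step 12
Reactants: 15 allenyl carbinol
Product: 16 allenyl ketone (8α-C(O)–CH=C=C(CH3)2)
Conditions: Dess–Martin periodinane, pyridine, CH2Cl2, 0 °C
Reagents that add atoms: none
Why: Buffered Dess–Martin oxidation of the allenyl carbinol gives the allenyl ketone without harming the silyl dienol ether.

Step 13
Reactants: 16 allenyl ketone
Product: 17 tricyclic adduct (5-en-7-one, 1-(triisopropylsilyloxy)-1-ene, 4,4-dimethyl, 10β-methyl, 8β-H, 9α-H)
Conditions: toluene, BHT (cat.), 80 °C
Reagents that add atoms: none
Why: The allenyl ketone and the silyloxydiene should combine in a concerted, asynchronous [4+2] cycloaddition in which the nucleophilic diene terminus C10 bonds to the electrophilic central allene carbon C5 ahead of the C3–C4 bond, so that the conjugated 5-en-7-one and the C1 silyl enol ether emerge directly. The closest known reaction type is the intramolecular Diels–Alder reaction of allenyl carbonyl compounds through their distal double bond, as in the arene–allene cycloadditions of allenyl amides. Ring A is the new cyclohexene, and ring B closes through the four-atom tether C6–C7–C8–C9 in the way a 1,7,9-decatriene gives a fused bicycle, trans-fused here to ring C. The one new stereocentre, C10, is controlled by allylic 1,3-strain: the bulky silyloxy group cis to C9 keeps H-9 in the diene plane, so the tethered allene reaches the face that puts the C10 methyl anti to H-9 (10β). The step needs the distal and not the conjugated allene bond to react; the trans fusion at C8–C9 forbids the five-membered ring that the conjugated bond would have to close, and the reacting carbon C5 is sp-hybridised and unhindered. It also needs the (Z)-dienol ether from step 9, whose C9 substituent points away from C2 so that the s-cis diene can reach the allene.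

Step 14
Reactants: 17 tricyclic adduct
Product: 18 7β-allylic alcohol
Conditions: NaBH4, CeCl3·7H2O, MeOH–CH2Cl2, −78 °C
Reagents that add atoms: none
Why: Luche reduction: 1,2-hydride addition to the enone from the α face (axial attack, as for steroidal 5-en-7-ones) gives the equatorial 7β-alcohol while the C1 carbonyl stays masked as its silyl enol ether.

Step 15
Reactants: 18 7β-allylic alcohol
Product: 19 1-ketone (7β-OH, 5-ene, 12β-CH2CH(OMe)2)
Conditions: HF·pyridine, MeOH–THF, 0 °C to rt
Reagents that add atoms: methanol CO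
Why: Fluoride-assisted protodesilylation of the silyl enol ether reveals the C1 ketone and the acidic methanol converts the methyl enol ether into its dimethyl acetal (acetalisation), removing both electron-rich alkenes before the hydration.

Step 16
Reactants: 19 1-ketone
Product: 20 5α,7β-dihydroxy 1-ketone
Conditions: Mn(dpm)3 (cat.), PhSiH3, O2 (1 atm), iPrOH–CH2Cl2, 0 °C to rt
Reagents that add atoms: dioxygen O=O
Why: Mukaiyama hydration (metal-hydride hydrogen atom transfer to C6, then trapping of the tertiary C5 radical by O2) should deliver oxygen from the α face, anti to the axial C10 and C4β methyl groups, giving the trans-fused 5α-alcohol.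

Step 17
Reactants: 20 5α,7β-dihydroxy 1-ketone
Product: 21 1α,5α,7β-triol
Conditions: Et2BOMe, NaBH4, THF–MeOH, −78 °C; then MeOH co-evaporation
Reagents that add atoms: none
Why: Narasaka–Prasad reduction: the diethylboron chelate between the 5α-oxygen and the C1 carbonyl covers the α face, so external hydride attacks from the β face and gives the syn-1,3-diol, that is the axial 1α-alcohol.

Step 18
Reactants: 21 1α,5α,7β-triol
Product: 22 1α,7β-diacetate (5α-OH free)
Conditions: Ac2O, DMAP, pyridine, rt to 40 °C
Reagents that add atoms: acetic anhydride CC(=O)OC(C)=O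
Why: Acylation under DMAP catalysis esterifies the two secondary alcohols at C1 and C7, while the tertiary 5α-alcohol flanked by two quaternary carbons should stay free.

Step 19
Reactants: 22 1α,7β-diacetate
Product: 24 lactol (spiro 5-hydroxy-γ-butyrolactone at C12, anomers), via carboxylic acid 23 (not isolated)
Conditions: H2 (1 atm), Pd/C, EtOAc, rt; then AcOH–H2O (4:1), 40 °C
Reagents that add atoms: water O
Why: Hydrogenolysis of the benzyl ester and acid hydrolysis of the dimethyl acetal give the γ-aldehyde acid, which closes spontaneously to the five-membered lactol (pseudo-acid), the acetates and the tertiary alcohol being stable to aqueous acetic acid.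

Step 20
Reactants: 24 lactol
Product: 25 enol lactone (spiro furan-2(3H)-one at C12)
Conditions: MsCl, Et3N, CH2Cl2, 0 °C to rt
Reagents that add atoms: none
Why: Sulfonylation of the lactol hydroxyl and base-induced elimination towards the only adjacent C–H (C12 is quaternary) should give the enol lactone, as in glycal formation from 2-deoxyglycosyl donors.

Step 21
Reactants: 25 enol lactone
Product: 27 spirocaesalmin, via bromo lactol 26 (not isolated)
Conditions: NBS, THF–H2O, 0 °C; then Ag2O, CH2Cl2, rt, dark
Reagents that add atoms: water O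
Why: Bromohydrin formation, with Br+ entering from the open C11-side face anti to the cis C14 ester and water adding at the acetal carbon whose anomers equilibrate, followed by Ag2O-assisted halohydrin cyclisation with inversion at the bromine-bearing carbon, should place the epoxide oxygen on the C14-side face that a direct epoxidation would not reach.

Compound list

1 | (E)-2-methylbut-2-enoyl chloride (tigloyl chloride) | C/C=C(\C)C(=O)Cl | starting material
2 | S-ethyl (E)-2-methylbut-2-enethioate | C/C=C(\C)C(=O)SCC | intermediate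
3 | S-ethyl (E)-4-bromo-2-methylbut-2-enethioate | BrC/C=C(\C)C(=O)SCC | intermediate
4 | Meldrum's acid (2,2-dimethyl-1,3-dioxane-4,6-dione) | CC1(C)OC(=O)CC(=O)O1 | starting material
5 | 5-[(E)-4-(ethylsulfanyl)-3-methyl-4-oxobut-2-en-1-yl]-2,2-dimethyl-1,3-dioxane-4,6-dione | CCSC(=O)/C(C)=C/CC1C(=O)OC(C)(C)OC1=O | intermediate
6 | methyl (E)-4-oxobut-2-enoate | COC(=O)/C=C/C=O | starting material
7 | ring-C aldehyde: all-trans cyclopentane spiro-fused at C12 to the dioxanedione; 14β-CO2Me, 8α-CHO, 9β-CH(CH3)C(O)SEt (C10 epimers) | COC(=O)[C@H]1[C@H](C=O)[C@@H](C(C)C(=O)SCC)CC12C(=O)OC(C)(C)OC2=O | intermediate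
8 | acylal acid: C7 methoxy acetal carbon bridged through O to the 12α-carbonyl; 12β-CO2H (C7 anomers) | COC(=O)[C@H]1[C@H](C2OC)[C@@H](C(C)C(=O)SCC)C[C@]1(C(O)=O)C(=O)O2 | intermediate
9 | acid chloride of 8 (12β-COCl) | COC(=O)[C@H]1[C@H](C2OC)[C@@H](C(C)C(=O)SCC)C[C@]1(C(Cl)=O)C(=O)O2 | intermediate
10 | 12β-formyl acylal | COC(=O)[C@H]1[C@H](C2OC)[C@@H](C(C)C(=O)SCC)C[C@]1(C=O)C(=O)O2 | intermediate
11 | 12β-(2-methoxyethenyl) acylal (E/Z mixture) | COC(=O)[C@H]1[C@H](C2OC)[C@@H](C(C)C(=O)SCC)C[C@]1(C=COC)C(=O)O2 | intermediate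
12 | vinyl ketone: 9β-CH(CH3)C(O)CH=CH2 | COC(=O)[C@H]1[C@H](C2OC)[C@@H](C(C)C(=O)C=C)C[C@]1(C=COC)C(=O)O2 | intermediate
13 | silyl dienol ether: 9β-[(Z)-C(CH3)=C(OTIPS)–CH=CH2] | COC(=O)[C@H]1[C@H](C2OC)[C@@H](/C(C)=C(\O[Si](C(C)C)(C(C)C)C(C)C)C=C)C[C@]1(C=COC)C(=O)O2 | intermediate
14 | aldehyde benzyl ester: 8α-CHO, 12α-CO2Bn, 12β-(2-methoxyethenyl), 14β-CO2Me | COC(=O)[C@H]1[C@H](C=O)[C@@H](/C(C)=C(\O[Si](C(C)C)(C(C)C)C(C)C)C=C)C[C@]1(C=COC)C(=O)OCc1ccccc1 | intermediate
15 | allenyl carbinol: 8α-CH(OH)–CH=C=C(CH3)2 (C7 epimers) | COC(=O)[C@H]1[C@H](C(O)C=C=C(C)C)[C@@H](/C(C)=C(\O[Si](C(C)C)(C(C)C)C(C)C)C=C)C[C@]1(C=COC)C(=O)OCc1ccccc1 | intermediate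
16 | allenyl ketone: 8α-C(O)–CH=C=C(CH3)2 | COC(=O)[C@H]1[C@H](C(=O)C=C=C(C)C)[C@@H](/C(C)=C(\O[Si](C(C)C)(C(C)C)C(C)C)C=C)C[C@]1(C=COC)C(=O)OCc1ccccc1 | intermediate
17 | tricyclic adduct: 5-en-7-one, 1-(triisopropylsilyloxy)-1-ene, 4,4-dimethyl, 10β-methyl, 8β-H, 9α-H | COC(=O)[C@H]1[C@@H]2C(=O)C=C3C(C)(C)CC=C(O[Si](C(C)C)(C(C)C)C(C)C)[C@]3(C)[C@H]2C[C@]1(C=COC)C(=O)OCc1ccccc1 | intermediate
18 | 7β-allylic alcohol of 17 | COC(=O)[C@H]1[C@@H]2[C@@H](O)C=C3C(C)(C)CC=C(O[Si](C(C)C)(C(C)C)C(C)C)[C@]3(C)[C@H]2C[C@]1(C=COC)C(=O)OCc1ccccc1 | intermediate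
19 | 1-ketone: 7β-OH, 5-ene, 12β-CH2CH(OMe)2, 12α-CO2Bn | COC(=O)[C@H]1[C@@H]2[C@@H](O)C=C3C(C)(C)CCC(=O)[C@]3(C)[C@H]2C[C@]1(CC(OC)OC)C(=O)OCc1ccccc1 | intermediate
20 | 5α,7β-dihydroxy 1-ketone | COC(=O)[C@H]1[C@@H]2[C@@H](O)C[C@@]3(O)C(C)(C)CCC(=O)[C@]3(C)[C@H]2C[C@]1(CC(OC)OC)C(=O)OCc1ccccc1 | intermediate
21 | 1α,5α,7β-triol | COC(=O)[C@H]1[C@@H]2[C@@H](O)C[C@@]3(O)C(C)(C)CC[C@H](O)[C@]3(C)[C@H]2C[C@]1(CC(OC)OC)C(=O)OCc1ccccc1 | intermediate
22 | 1α,7β-diacetate (5α-OH free, benzyl ester, dimethyl acetal) | COC(=O)[C@H]1[C@@H]2[C@@H](OC(C)=O)C[C@@]3(O)C(C)(C)CC[C@H](OC(C)=O)[C@]3(C)[C@H]2C[C@]1(CC(OC)OC)C(=O)OCc1ccccc1 | intermediate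
23 | carboxylic acid of 22 (12α-CO2H) | COC(=O)[C@H]1[C@@H]2[C@@H](OC(C)=O)C[C@@]3(O)C(C)(C)CC[C@H](OC(C)=O)[C@]3(C)[C@H]2C[C@]1(CC(OC)OC)C(O)=O | intermediate
24 | lactol: spiro 5-hydroxy-γ-butyrolactone at C12 (anomers) | COC(=O)[C@H]1[C@@H]2[C@@H](OC(C)=O)C[C@@]3(O)C(C)(C)CC[C@H](OC(C)=O)[C@]3(C)[C@H]2C[C@]12C(=O)OC(O)C2 | intermediate
25 | enol lactone: spiro furan-2(3H)-one at C12 | COC(=O)[C@H]1[C@@H]2[C@@H](OC(C)=O)C[C@@]3(O)C(C)(C)CC[C@H](OC(C)=O)[C@]3(C)[C@H]2C[C@]12C(=O)OC=C2 | intermediate
26 | bromo lactol: 4-bromo-5-hydroxy lactone, Br on the C11-side face (anomers) | COC(=O)[C@H]1[C@@H]2[C@@H](OC(C)=O)C[C@@]3(O)C(C)(C)CC[C@H](OC(C)=O)[C@]3(C)[C@H]2C[C@]12C(=O)OC(O)[C@H]2Br | intermediate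
27 | spirocaesalmin | COC(=O)[C@H]1[C@@H]2[C@@H](OC(C)=O)C[C@@]3(O)C(C)(C)CC[C@H](OC(C)=O)[C@]3(C)[C@H]2C[C@]12C(=O)O[C@@H]1O[C@@H]12 | target

Total step count: 21. Longest linear sequence: 21 steps (1 to 27).

Steps most likely to fail

Step 13. The cycloaddition joins three fully substituted carbons, so it may be outrun by dimerisation or ene-type reactions of the allenone, or the diene may add stepwise to the conjugated allene bond. The fallback sets out from 16 and comes back at 19, making the two bonds one after the other by polar chemistry. Me2AlCl at −78 °C should trigger an intramolecular Mukaiyama–Michael addition of C10 to the central allene carbon C5 and give, after aqueous work-up, the ring-B cyclohexenone vinyl ketone F1 (C5 isopropyl, C10 bearing methyl and C(O)CH=CH2). KOtBu in THF should then deprotonate the isopropyl methine (γ position of the enone) and close ring A by intramolecular vinylogous Michael addition of C4 to C3 (Robinson-type) to give the tricyclic 1,7-diketone F2. Luche reduction (NaBH4, CeCl3·7H2O) of the enone carbonyl, the neopentyl C1 ketone being much slower, gives the 7β-hydroxy 1-ketone enol ether F3, and PPTS in MeOH converts its enol ether into the acetal 19.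

Step 4. The second Michael addition, onto the α-methyl thioenoate, may be slow, so that the open-chain adduct accumulates, reverts by retro-Michael reaction or erodes in enantiopurity. The fallback sets out from 5 (with 6) and comes back at 7. The iminium-catalysed Michael addition is stopped at −20 °C at the open-chain Michael adduct F4, and ring C is closed in a separate operation by a DBU-mediated intramolecular Michael addition under thermodynamic control.

Step 17. Facial selectivity may be poor, with hydride delivered from the α face through the C5 alkoxide to give the 1β-alcohol. The fallback sets out from 19 and comes back at 21. The C1 ketone is reduced before C5 carries oxygen, with LiBH(s-Bu)3 at −78 °C under steric approach control (equatorial attack, axial alcohol), to the 1α,7β-diol F5; the Mukaiyama hydration of step 16 is then run on F5 to reach 21.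

Further compounds

F1 | step 13 | ring-B cyclohexenone vinyl ketone (C5 isopropyl, C10 methyl and C(O)CH=CH2) | COC(=O)[C@H]1[C@@H]2C(=O)C=C(C(C)C)[C@](C)(C(=O)C=C)[C@H]2C[C@]1(C=COC)C(=O)OCc1ccccc1
F2 | step 13 | tricyclic 1,7-diketone (5-ene, 12β-(2-methoxyethenyl)) | COC(=O)[C@H]1[C@@H]2C(=O)C=C3C(C)(C)CCC(=O)[C@]3(C)[C@H]2C[C@]1(C=COC)C(=O)OCc1ccccc1
F3 | step 13 | 7β-hydroxy 1-ketone enol ether | COC(=O)[C@H]1[C@@H]2[C@@H](O)C=C3C(C)(C)CCC(=O)[C@]3(C)[C@H]2C[C@]1(C=COC)C(=O)OCc1ccccc1
F4 | step 4 | open-chain Michael adduct (C12–C14 bond formed, ring C open) | COC(=O)[C@@H](CC=O)C1(C/C=C(\C)C(=O)SCC)C(=O)OC(C)(C)OC1=O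
F5 | step 17 | 1α,7β-diol (5-ene, dimethyl acetal, benzyl ester) | COC(=O)[C@H]1[C@@H]2[C@@H](O)C=C3C(C)(C)CC[C@H](O)[C@]3(C)[C@H]2C[C@]1(CC(OC)OC)C(=O)OCc1ccccc1
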